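Analysis of the target

Target 26 is made of two flavonoid units joined by one C–C bond. C4 of an isoflavan (ring A with a 7-hydroxyl, pyran ring C, and the 3-hydroxy-2,4-dimethoxyphenyl ring B on C3) is bonded to C6 of a 5,7-dihydroxy-2-(4-hydroxyphenyl)chroman-4-one, whose phloroglucinol-type ring is called ring D here. There are three stereocentres. C3 (R) and C4 (S) of the isoflavan are adjacent and trans on ring C. C2 (S) of the flavanone lies across ring D, too far away to be controlled by them. The sensitive points are the five free phenols, the flavanone O1–C2 bond (it opens by retro-oxa-Michael reaction under base and scrambles C2), and C4, a diarylmethine on a trioxygenated ring whose C–aryl bonds can be broken by acid. The difficulties are the trans C3/C4 relationship, three electron-rich rings of similar reactivity, and the need to tell the three oxygens of ring D apart so that the pyranone is fused on the side that makes the flavanone 6-linked and not 8-linked. The strategy rests on two features. First, C4 carries ring D, whose three oxygens stabilise a cation at C4, while C4a of ring A is ortho to O1 and para to the C7 oxygen and is therefore the nucleophilic carbon of a resorcinol-type ether tied to C4 through O1–C2–C3. Second, before the pyranone is fused, ring D is locally symmetric: the two carbons flanking its para oxygen are equivalent.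

Retrosynthetic reasoning

Target 26 is traced back to its pentabenzyl ether 25. Five O–benzyl bonds are cut, and no skeletal bond, because all phenols can then be released in one neutral hydrogenolysis. Base would open the flavanone and acid would attack the C4–aryl bonds. The forward step must stop before the benzylic C2–O1 bond or the ketone of the flavanone is reduced.

25 is opened at O1–C2 of the flavanone to the 2'-hydroxychalcone 24. The phenol that closes this bond is already in place. The stereocentre created is remote from C3 and C4, so a chiral catalyst has to choose the enone face, and it has to do so faster than the uncatalysed closure.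

24 is the unmasked form of methoxymethyl ether 23, and 23 is cut at the enone double bond into methyl ketone 20 and aldehyde 21. The condensation builds the three-carbon bridge from a commercial aldehyde. Keeping the acetal on the phenol during the basic condensation prevents an early, racemic ring closure.

20 is cut at the bond between the acetyl carbon and ring D, which leads through aryllithium 19 to 18. The cut is placed there, and after ring C exists, because ring D of 18 is still symmetric. Both carbons next to the methoxymethoxy group lie between that acetal and a benzyloxy group, and the acetal is the strongest lithium-directing group in the molecule. The acetyl group therefore ends up ortho to the one oxygen that becomes the flavanone O1, and the flavanone can only be 6-linked. An electrophilic acetylation of the free phenol was not chosen: it would need acid that the benzyl ethers and the C4 linkage do not tolerate, and it would have to discriminate three electron-rich rings.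

18 is cut at C4–C4a, leading through cation 17 to carbinol 16. This bond is favoured from both sides: ring D makes the C4 cation easy to form, and C4a is the most nucleophilic carbon of ring A. Cutting C4–ring D instead would require an intermolecular arylation by a phloroglucinol triether with two kinds of nucleophilic carbon. Cutting O1–C2 last would leave the C4 centre to an acyclic reaction. The forward step closes ring C, joins the two halves and sets C4 from the existing C3 centre. The carbinol configuration of 16 is irrelevant because it is lost on ionisation.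

16 is cut at the O–CH2 bond into diol 14 and phenol 15. The primary alcohol of 14 is far less hindered than the secondary benzylic one, so a redox etherification can select it without protecting groups.

14 comes from aldol adduct 13 by reductive removal of the auxiliary, and 13 is cut at the future C3–C4 bond into imide 8 (as its boron enolate 12) and aldehyde 11. This one bond formation joins ring B to ring D and fixes the configuration of the future C3 through the auxiliary. The imide carbonyl carbon becomes C2 at the alcohol oxidation level, and the aldehyde carbon becomes C4 with the hydroxyl that is later ionised.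

8 is cut at the N-acyl bond into acid 5 and auxiliary 6, with mixed anhydride 7 as the activated form. 5 comes from ester 4, 4 from aryl bromide 3 by cross-coupling of a two-carbon ester unit, 3 from benzyl ether 2 by bromination, and 2 from phenol 1. The phenol must be benzylated before bromination: in 2 the outer methoxy groups direct the halogen to the carbon that becomes the attachment point of ring B, whereas free 1 would react para to its hydroxyl.

11 comes from 10 by benzylation of the two ortho hydroxyls, and 10 from aldehyde 9 by etherification of its most acidic, para hydroxyl. This order gives the para oxygen a different protecting group from the two ortho oxygens at the outset, and the whole route depends on that difference.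

Alternatives that were turned down

Alternative 1: The pyranone ring of the flavanone is closed last, by cutting the bond between the ketone carbon and ring D. The forward step activates the enantiopure β-aryloxy acid A2 as a mixed anhydride with a perfluorinated carboxylic anhydride. The acylium carbon then attacks one of the two equivalent ring D carbons next to the ether oxygen and gives A1. In its favour, the local symmetry removes every regiochemical question, and the flavanone stereocentre is brought in as a preformed C–O centre instead of by a catalyst-controlled conjugate addition. On that point it is stronger than the chosen plan. Against it, that centre is a benzylic aryl ether next to a para-oxygenated ring. In an acidic acylating medium it can ionise (hence the carbonate on that oxygen) or be lost by β-elimination of the phenol. The same medium acts on the acid-labile C4–aryl bonds. The alternative also solves only the last ring; the trans-3,4-diaryl isoflavan 18 or a close relative is still needed. The chosen plan gives up the substrate-defined flavanone centre. In return it finishes under basic and then neutral conditions that spare the C4 linkage, and a wrong C2 epimer is a diastereomer that can be separated and recycled through the chalcone.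

Alternative 2: Ring D itself is disconnected by cutting two C–C bonds to one of its carbons, which leads back to the C4-bound 1,3-diketone A4. In the forward step a strong amide base forms the polyanion of A4. A carbonate ester carboxylates one terminal carbanion, the other closes onto the new ester in a Claisen condensation, and enolisation gives triol A3. In its favour, the C4 substituent is introduced as a simple soft carbon nucleophile, there is no arene regiochemistry, and no cation sits next to the C3–H bond in its key step. Against it, a 3-substituted pentane-2,4-dione with a bulky secondary substituent has to be deprotonated at both methyl groups, and retro-Claisen deacylation and O-acylation compete. More seriously, A3 has three free hydroxyls of which the two ortho ones cannot be told from the para one by simple means. A later pyranone fusion could then use an oxygen ortho or para to C4 and give 8- and 6-linked flavanones. The chosen plan is shorter and carries the oxygen pattern of ring D already differentiated from aldehyde 9. Its ring-forming step uses ring D both as the activating group and as a finished part of the skeleton.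

Alternative 3: Ring C is cut at C3–C4 and at O1–C2. In the forward step the enamine formed from aldehyde A6 and a chiral diarylprolinol silyl ether adds to the ortho-quinone methide A8 released from carbinol A7. The phenol then closes onto the aldehyde carbon to give lactol A5. In its favour, both isoflavan stereocentres come from one catalytic asymmetric step and two simple fragments, without an auxiliary. On step economy and on the use of catalysis it is stronger than the chosen plan. Against it, A8 carries a doubly ortho-substituted aryl group on the methide carbon, which twists out of conjugation and shields the electrophilic carbon. A6 is an arylacetaldehyde that self-condenses easily, and its α-carbon (the future C3) remains epimerisable in A5 through ring-chain tautomerism. The lactol carbon must afterwards be reduced to CH2, either with acid that endangers the C4 linkage or in two further steps. The chosen plan uses a stoichiometric auxiliary and more steps. In return C3 is set by a well-understood enolate face selection and is never again α to a carbonyl, and C2 arrives at the correct oxidation level.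

Key step: step 11

Assumption: the thiourea of step 15 is taken as whichever pseudo-enantiomer, quinidine- or quinine-derived, favours the (2S) flavanone. Its sense of induction is to be confirmed on a simple 2'-hydroxychalcone.

Step 1
Reactants: 1 2,6-dimethoxyphenol
Product: 2 2-(benzyloxy)-1,3-dimethoxybenzene
Conditions: BnBr, K2CO3, DMF, rt
Reagents that add atoms: benzyl bromide, BrCc1ccccc1
Why: Williamson etherification; the benzyl group masks the phenol so that the next substitution is steered by the two methoxy groups, and it is removed in the final hydrogenolysis.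

Step 2
Reactants: 2 2-(benzyloxy)-1,3-dimethoxybenzene
Product: 3 3-(benzyloxy)-1-bromo-2,4-dimethoxybenzene
Conditions: NBS (1.0 equiv), MeCN, 0 °C → rt
Reagents that add atoms: N-bromosuccinimide, O=C1CCC(=O)N1Br
Why: Electrophilic aromatic bromination; the central benzyloxy group of the 1,2,3-trioxygenated ring is twisted out of conjugation, so the halogen should enter ortho to one methoxy group and para to the other, which is the substitution pattern of ring B.

Step 3
Reactants: 3 3-(benzyloxy)-1-bromo-2,4-dimethoxybenzene
Product: 4 ethyl 2-[3-(benzyloxy)-2,4-dimethoxyphenyl]acetate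
Conditions: BrZnCH2CO2Et (0.5 M in THF), Pd2(dba)3 (cat.), 2-dicyclohexylphosphino-2',4',6'-triisopropylbiphenyl (cat.), THF, 65 °C
Reagents that add atoms: (2-ethoxy-2-oxoethyl)zinc bromide, CCOC(=O)C[Zn]Br
Why: Negishi-type cross-coupling of a Reformatsky zinc enolate; zerovalent palladium with a bulky biarylphosphine inserts into the hindered, electron-rich C–Br bond, and the neutral zinc reagent leaves the benzyl ether untouched.

Step 4
Reactants: 4 ethyl 2-[3-(benzyloxy)-2,4-dimethoxyphenyl]acetate
Product: 5 2-[3-(benzyloxy)-2,4-dimethoxyphenyl]acetic acid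
Conditions: LiOH·H2O, THF/H2O, rt; then 1 M HCl
Reagents that add atoms: lithium hydroxide, [Li+].[OH-]
Why: Ester saponification; no other group in 4 reacts with aqueous hydroxide.

Step 5
Reactants: 5 2-[3-(benzyloxy)-2,4-dimethoxyphenyl]acetic acid; 6 (4S)-4-benzyl-1,3-oxazolidin-2-one
Product: 8 (4S)-4-benzyl-3-{2-[3-(benzyloxy)-2,4-dimethoxyphenyl]acetyl}-1,3-oxazolidin-2-one, via mixed pivalic anhydride 7 (not isolated)
Conditions: PivCl, Et3N, THF, −20 °C; then 6, LiCl, −20 °C → rt
Reagents that add atoms: none
Why: N-acylation of the oxazolidinone through a mixed anhydride; the auxiliary attacks the unhindered arylacetyl carbonyl and not the pivaloyl carbonyl, and LiCl with Et3N makes the N–H reactive enough without a strong base.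

Step 6
Reactants: 9 2,4,6-trihydroxybenzaldehyde
Product: 10 2,6-dihydroxy-4-(methoxymethoxy)benzaldehyde
Conditions: MOMCl (1.0 equiv), i-Pr2NEt (1.1 equiv), THF, −10 → 0 °C
Reagents that add atoms: chloromethyl methyl ether, COCCl
Why: Williamson-type O-alkylation; the 4-hydroxyl is the most acidic (para to the formyl group) and is not held in a hydrogen bond to the carbonyl, so one equivalent of electrophile at low temperature should favour the 4-ether, with bis-ethers and unreacted 9 removed by chromatography.

Step 7
Reactants: 10 2,6-dihydroxy-4-(methoxymethoxy)benzaldehyde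
Product: 11 2,6-bis(benzyloxy)-4-(methoxymethoxy)benzaldehyde
Conditions: BnBr (2.4 equiv), K2CO3, DMF, 60 °C
Reagents that add atoms: benzyl bromide, BrCc1ccccc1
Why: Williamson etherification of both ortho phenols; warm DMF is needed for the hydrogen-bonded hydroxyl, and the acetal and the aldehyde are stable to carbonate.

Step 8
Reactants: 8 (4S)-4-benzyl-3-{2-[3-(benzyloxy)-2,4-dimethoxyphenyl]acetyl}-1,3-oxazolidin-2-one; 11 2,6-bis(benzyloxy)-4-(methoxymethoxy)benzaldehyde
Product: 13 (4S)-4-benzyl-3-{(2S,3S)-2-[3-(benzyloxy)-2,4-dimethoxyphenyl]-3-[2,6-bis(benzyloxy)-4-(methoxymethoxy)phenyl]-3-hydroxypropanoyl}-1,3-oxazolidin-2-one, via Z-dibutylboron enolate 12 (not isolated)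
Conditions: Bu2BOTf, i-Pr2NEt, CH2Cl2, −78 → 0 °C; then 11, −78 → 0 °C; pH 7 buffer, MeOH, 30% H2O2, 0 °C
Reagents that add atoms: none
Why: Evans syn aldol; the Z boron enolate reacts through a chair-like Zimmerman–Traxler arrangement with the auxiliary carbonyl turned away from boron, and the benzyl group of the auxiliary blocks one enolate face, which sets the α-carbon (2S, the future C3 with R configuration); the carbinol centre (3S) is also formed but is erased in step 11, so only the enolate face selection matters.

Step 9
Reactants: 13 (4S)-4-benzyl-3-{(2S,3S)-2-[3-(benzyloxy)-2,4-dimethoxyphenyl]-3-[2,6-bis(benzyloxy)-4-(methoxymethoxy)phenyl]-3-hydroxypropanoyl}-1,3-oxazolidin-2-one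
Product: 14 (1S,2R)-2-[3-(benzyloxy)-2,4-dimethoxyphenyl]-1-[2,6-bis(benzyloxy)-4-(methoxymethoxy)phenyl]propane-1,3-diol
Conditions: LiBH4, MeOH (1 equiv), THF, 0 °C; then water
Reagents that add atoms: none
Why: Reductive cleavage of the N-acyl oxazolidinone; hydride attacks the exocyclic carbonyl and carries it to the primary alcohol without enolisation, so the α-centre is kept, and the auxiliary is released for recovery.

Step 10
Reactants: 14 (1S,2R)-2-[3-(benzyloxy)-2,4-dimethoxyphenyl]-1-[2,6-bis(benzyloxy)-4-(methoxymethoxy)phenyl]propane-1,3-diol; 15 3-(benzyloxy)phenol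
Product: 16 (1S,2R)-2-[3-(benzyloxy)-2,4-dimethoxyphenyl]-1-[2,6-bis(benzyloxy)-4-(methoxymethoxy)phenyl]-3-[3-(benzyloxy)phenoxy]propan-1-ol
Conditions: PPh3, DIAD, THF, 0 °C → rt
Reagents that add atoms: none
Why: Mitsunobu etherification; the primary alcohol is activated in preference to the secondary carbinol, which is flanked by a doubly ortho-substituted ring and a branched carbon, and the phenol is acidic enough to serve as the nucleophile; no stereocentre is touched.

Step 11
Reactants: 16 (1S,2R)-2-[3-(benzyloxy)-2,4-dimethoxyphenyl]-1-[2,6-bis(benzyloxy)-4-(methoxymethoxy)phenyl]-3-[3-(benzyloxy)phenoxy]propan-1-ol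
Product: 18 (3R,4S)-7-(benzyloxy)-3-[3-(benzyloxy)-2,4-dimethoxyphenyl]-4-[2,6-bis(benzyloxy)-4-(methoxymethoxy)phenyl]chromane, via benzylic cation 17 (not isolated)
Conditions: Sc(OTf)3 (10 mol%), 4 Å MS, CH2Cl2/MeNO2 (9:1), 0.01 M, −20 °C → rt
Reagents that add atoms: none
Why: Sc(OTf)3 ionises the benzylic carbinol of 16 to cation 17, whose charge is spread over ring D and its three ether oxygens, so the carbinol configuration and any syn/anti leakage from step 8 no longer matter. The closest known reaction type is the acid-mediated intramolecular Friedel–Crafts alkylation of 3-aryloxy-1-arylpropan-1-ols to 4-arylchromans. The tethered ring attacks through the carbon para to its benzyloxy group and ortho to the ether oxygen, and loss of a proton gives 18; ring C closes as a six-membered ring in which the attacked arene bond (C4a–C8a) lies inside the new ring (endo with respect to the nucleophilic π bond) and the cationic carbon is the trigonal acceptor. The new C4 centre is controlled by C3: allylic strain with the ortho benzyloxy groups holds the C3–H bond in the plane of the cation, the tether carbon C2 then lies on one face and ring B on the other, and closure through a chair-like arrangement with both aryl groups pseudo-equatorial should give the 3,4-trans (4S) product. The alkylation is reversible under the same catalyst, so a cis isomer can reopen and drain to the trans isomer. Three selectivities are needed: para over ortho closure (the ortho carbon lies between two oxygens and would press a 5-benzyloxy group against the C4 aryl group), ring closure over loss of the C3 proton (secured by the intramolecular six-membered attack of a resorcinol-type ring, the low temperature and the absence of base), and intramolecular over intermolecular alkylation (secured by high dilution). A catalytic Lewis acid with molecular sieves is used so that the methoxymethyl acetal survives.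

Step 12
Reactants: 18 (3R,4S)-7-(benzyloxy)-3-[3-(benzyloxy)-2,4-dimethoxyphenyl]-4-[2,6-bis(benzyloxy)-4-(methoxymethoxy)phenyl]chromane
Product: 20 1-{2,4-bis(benzyloxy)-3-[(3R,4S)-7-(benzyloxy)-3-(3-(benzyloxy)-2,4-dimethoxyphenyl)chroman-4-yl]-6-(methoxymethoxy)phenyl}ethan-1-one, via aryllithium 19 (not isolated)
Conditions: n-BuLi (1.2 equiv), THF, −30 °C; then MeC(O)N(OMe)Me, −78 → 0 °C; aq. NH4Cl
Reagents that add atoms: N-methoxy-N-methylacetamide, CC(=O)N(C)OC
Why: Directed ortho-metalation followed by acylation; the acetal oxygens bind the base and deliver it to the carbon between the methoxymethoxy and benzyloxy groups, the two such carbons are interconverted by rotation about the C4–aryl bond and give the same product, and the N-methoxy-N-methylamide stops at the ketone through its chelated tetrahedral adduct.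

Step 13
Reactants: 20 1-{2,4-bis(benzyloxy)-3-[(3R,4S)-7-(benzyloxy)-3-(3-(benzyloxy)-2,4-dimethoxyphenyl)chroman-4-yl]-6-(methoxymethoxy)phenyl}ethan-1-one; 21 4-(benzyloxy)benzaldehyde
Product: 23 (E)-1-{2,4-bis(benzyloxy)-3-[(3R,4S)-7-(benzyloxy)-3-(3-(benzyloxy)-2,4-dimethoxyphenyl)chroman-4-yl]-6-(methoxymethoxy)phenyl}-3-[4-(benzyloxy)phenyl]prop-2-en-1-one, via β-hydroxy ketone 22 (not isolated)
Conditions: KOH, EtOH/THF, rt → 40 °C
Reagents that add atoms: none
Why: Claisen–Schmidt condensation; the aldehyde cannot enolise, dehydration of the aldol by the E1cB path gives the E enone, and the acetal on the ortho oxygen prevents ring closure under the basic conditions.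

Step 14
Reactants: 23 (E)-1-{2,4-bis(benzyloxy)-3-[(3R,4S)-7-(benzyloxy)-3-(3-(benzyloxy)-2,4-dimethoxyphenyl)chroman-4-yl]-6-(methoxymethoxy)phenyl}-3-[4-(benzyloxy)phenyl]prop-2-en-1-one
Product: 24 (E)-1-{2,4-bis(benzyloxy)-3-[(3R,4S)-7-(benzyloxy)-3-(3-(benzyloxy)-2,4-dimethoxyphenyl)chroman-4-yl]-6-hydroxyphenyl}-3-[4-(benzyloxy)phenyl]prop-2-en-1-one
Conditions: aq. HCl (3 M), THF, 40 °C
Reagents that add atoms: none
Why: Acid hydrolysis of an aryl methoxymethyl acetal, made easy by the ortho carbonyl; ring D is now deactivated by the enone, which should protect the C4–aryl bonds from acid, and the freed phenol is held by a hydrogen bond to the ketone.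

Step 15
Reactants: 24 (E)-1-{2,4-bis(benzyloxy)-3-[(3R,4S)-7-(benzyloxy)-3-(3-(benzyloxy)-2,4-dimethoxyphenyl)chroman-4-yl]-6-hydroxyphenyl}-3-[4-(benzyloxy)phenyl]prop-2-en-1-one
Product: 25 (2S)-5,7-bis(benzyloxy)-6-[(3R,4S)-7-(benzyloxy)-3-(3-(benzyloxy)-2,4-dimethoxyphenyl)chroman-4-yl]-2-[4-(benzyloxy)phenyl]chroman-4-one
Conditions: [3,5-bis(trifluoromethyl)phenyl]thiourea of 9-amino-9-deoxy-epi-quinidine or 9-amino-9-deoxy-epi-quinine (15 mol%, of the handedness that delivers the 2S flavanone), toluene, 0 °C → rt
Reagents that add atoms: none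
Why: Organocatalytic intramolecular oxa-Michael addition (6-endo-trig); the quinuclidine nitrogen deprotonates the phenol while the thiourea binds the enone carbonyl, so the catalyst chooses the enone face and should set C2 as S without help from the remote C3 and C4 centres; a 2R epimer would be a diastereomer and separable.

Step 16
Reactants: 25 (2S)-5,7-bis(benzyloxy)-6-[(3R,4S)-7-(benzyloxy)-3-(3-(benzyloxy)-2,4-dimethoxyphenyl)chroman-4-yl]-2-[4-(benzyloxy)phenyl]chroman-4-one
Product: 26 (2S)-5,7-dihydroxy-6-[(3R,4S)-7-hydroxy-3-(3-hydroxy-2,4-dimethoxyphenyl)chroman-4-yl]-2-(4-hydroxyphenyl)chroman-4-one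
Conditions: H2 (1 atm), Pd/C (10%), THF/MeOH, rt
Reagents that add atoms: none
Why: Catalytic hydrogenolysis of the five benzyl ethers under neutral conditions; without base the flavanone does not open, so C2 is kept, and the reaction is stopped at the end of hydrogen uptake to spare the ketone and the benzylic C2–O1 bond.

Compound list

1 | 2,6-dimethoxyphenol | COc1cccc(OC)c1O | starting material
2 | 2-(benzyloxy)-1,3-dimethoxybenzene | COc1cccc(OC)c1OCc1ccccc1 | intermediate
3 | 3-(benzyloxy)-1-bromo-2,4-dimethoxybenzene | COc1ccc(Br)c(OC)c1OCc1ccccc1 | intermediate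
4 | ethyl 2-[3-(benzyloxy)-2,4-dimethoxyphenyl]acetate | CCOC(=O)Cc1ccc(OC)c(OCc2ccccc2)c1OC | intermediate
5 | 2-[3-(benzyloxy)-2,4-dimethoxyphenyl]acetic acid | COc1ccc(CC(=O)O)c(OC)c1OCc1ccccc1 | intermediate
6 | (4S)-4-benzyl-1,3-oxazolidin-2-one | O=C1N[C@@H](Cc2ccccc2)CO1 | starting material
7 | 2-[3-(benzyloxy)-2,4-dimethoxyphenyl]acetic pivalic anhydride (not isolated) | COc1ccc(CC(=O)OC(=O)C(C)(C)C)c(OC)c1OCc1ccccc1 | intermediate
8 | (4S)-4-benzyl-3-{2-[3-(benzyloxy)-2,4-dimethoxyphenyl]acetyl}-1,3-oxazolidin-2-one | COc1ccc(CC(=O)N2C(=O)OC[C@@H]2Cc2ccccc2)c(OC)c1OCc1ccccc1 | intermediate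
9 | 2,4,6-trihydroxybenzaldehyde | O=Cc1c(O)cc(O)cc1O | starting material
10 | 2,6-dihydroxy-4-(methoxymethoxy)benzaldehyde | COCOc1cc(O)c(C=O)c(O)c1 | intermediate
11 | 2,6-bis(benzyloxy)-4-(methoxymethoxy)benzaldehyde | COCOc1cc(OCc2ccccc2)c(C=O)c(OCc2ccccc2)c1 | intermediate
12 | (Z)-dibutylboron enolate of 8 (not isolated) | CCCCB(CCCC)O/C(=C\c1ccc(OC)c(OCc2ccccc2)c1OC)N1C(=O)OC[C@@H]1Cc1ccccc1 | intermediate
13 | (4S)-4-benzyl-3-{(2S,3S)-2-[3-(benzyloxy)-2,4-dimethoxyphenyl]-3-[2,6-bis(benzyloxy)-4-(methoxymethoxy)phenyl]-3-hydroxypropanoyl}-1,3-oxazolidin-2-one | COc1ccc([C@H](C(=O)N2C(=O)OC[C@@H]2Cc2ccccc2)[C@H](O)c2c(OCc3ccccc3)cc(OCOC)cc2OCc2ccccc2)c(OC)c1OCc1ccccc1 | intermediate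
14 | (1S,2R)-2-[3-(benzyloxy)-2,4-dimethoxyphenyl]-1-[2,6-bis(benzyloxy)-4-(methoxymethoxy)phenyl]propane-1,3-diol | COc1ccc([C@H](CO)[C@H](O)c2c(OCc3ccccc3)cc(OCOC)cc2OCc2ccccc2)c(OC)c1OCc1ccccc1 | intermediate
15 | 3-(benzyloxy)phenol | Oc1cccc(OCc2ccccc2)c1 | starting material
16 | (1S,2R)-2-[3-(benzyloxy)-2,4-dimethoxyphenyl]-1-[2,6-bis(benzyloxy)-4-(methoxymethoxy)phenyl]-3-[3-(benzyloxy)phenoxy]propan-1-ol | COc1ccc([C@H](COc2cccc(OCc3ccccc3)c2)[C@H](O)c2c(OCc3ccccc3)cc(OCOC)cc2OCc2ccccc2)c(OC)c1OCc1ccccc1 | intermediate
17 | (2R)-2-[3-(benzyloxy)-2,4-dimethoxyphenyl]-1-[2,6-bis(benzyloxy)-4-(methoxymethoxy)phenyl]-3-[3-(benzyloxy)phenoxy]propan-1-ylium (not isolated) | COc1ccc([C@H](COc2cccc(OCc3ccccc3)c2)[CH+]c2c(OCc3ccccc3)cc(OCOC)cc2OCc2ccccc2)c(OC)c1OCc1ccccc1 | intermediate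
18 | (3R,4S)-7-(benzyloxy)-3-[3-(benzyloxy)-2,4-dimethoxyphenyl]-4-[2,6-bis(benzyloxy)-4-(methoxymethoxy)phenyl]chromane (3,4-trans) | COc1ccc([C@@H]2COc3cc(OCc4ccccc4)ccc3[C@H]2c2c(OCc3ccccc3)cc(OCOC)cc2OCc2ccccc2)c(OC)c1OCc1ccccc1 | intermediate
19 | {2,4-bis(benzyloxy)-3-[(3R,4S)-7-(benzyloxy)-3-(3-(benzyloxy)-2,4-dimethoxyphenyl)chroman-4-yl]-6-(methoxymethoxy)phenyl}lithium (not isolated) | COc1ccc([C@@H]2COc3cc(OCc4ccccc4)ccc3[C@H]2c2c(OCc3ccccc3)cc(OCOC)c([Li])c2OCc2ccccc2)c(OC)c1OCc1ccccc1 | intermediate
20 | 1-{2,4-bis(benzyloxy)-3-[(3R,4S)-7-(benzyloxy)-3-(3-(benzyloxy)-2,4-dimethoxyphenyl)chroman-4-yl]-6-(methoxymethoxy)phenyl}ethan-1-one | COc1ccc([C@@H]2COc3cc(OCc4ccccc4)ccc3[C@H]2c2c(OCc3ccccc3)cc(OCOC)c(C(C)=O)c2OCc2ccccc2)c(OC)c1OCc1ccccc1 | intermediate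
21 | 4-(benzyloxy)benzaldehyde | O=Cc1ccc(OCc2ccccc2)cc1 | starting material
22 | 1-{2,4-bis(benzyloxy)-3-[(3R,4S)-7-(benzyloxy)-3-(3-(benzyloxy)-2,4-dimethoxyphenyl)chroman-4-yl]-6-(methoxymethoxy)phenyl}-3-[4-(benzyloxy)phenyl]-3-hydroxypropan-1-one (both carbinol epimers, not isolated) | COc1ccc([C@@H]2COc3cc(OCc4ccccc4)ccc3[C@H]2c2c(OCc3ccccc3)cc(OCOC)c(C(=O)CC(O)c3ccc(OCc4ccccc4)cc3)c2OCc2ccccc2)c(OC)c1OCc1ccccc1 | intermediate
23 | (E)-1-{2,4-bis(benzyloxy)-3-[(3R,4S)-7-(benzyloxy)-3-(3-(benzyloxy)-2,4-dimethoxyphenyl)chroman-4-yl]-6-(methoxymethoxy)phenyl}-3-[4-(benzyloxy)phenyl]prop-2-en-1-one | COc1ccc([C@@H]2COc3cc(OCc4ccccc4)ccc3[C@H]2c2c(OCc3ccccc3)cc(OCOC)c(C(=O)/C=C/c3ccc(OCc4ccccc4)cc3)c2OCc2ccccc2)c(OC)c1OCc1ccccc1 | intermediate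
24 | (E)-1-{2,4-bis(benzyloxy)-3-[(3R,4S)-7-(benzyloxy)-3-(3-(benzyloxy)-2,4-dimethoxyphenyl)chroman-4-yl]-6-hydroxyphenyl}-3-[4-(benzyloxy)phenyl]prop-2-en-1-one | COc1ccc([C@@H]2COc3cc(OCc4ccccc4)ccc3[C@H]2c2c(OCc3ccccc3)cc(O)c(C(=O)/C=C/c3ccc(OCc4ccccc4)cc3)c2OCc2ccccc2)c(OC)c1OCc1ccccc1 | intermediate
25 | (2S)-5,7-bis(benzyloxy)-6-[(3R,4S)-7-(benzyloxy)-3-(3-(benzyloxy)-2,4-dimethoxyphenyl)chroman-4-yl]-2-[4-(benzyloxy)phenyl]chroman-4-one | COc1ccc([C@@H]2COc3cc(OCc4ccccc4)ccc3[C@H]2c2c(OCc3ccccc3)cc3c(c2OCc2ccccc2)C(=O)C[C@@H](c2ccc(OCc4ccccc4)cc2)O3)c(OC)c1OCc1ccccc1 | intermediate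
26 | (2S)-5,7-dihydroxy-6-[(3R,4S)-7-hydroxy-3-(3-hydroxy-2,4-dimethoxyphenyl)chroman-4-yl]-2-(4-hydroxyphenyl)chroman-4-one | COc1ccc([C@@H]2COc3cc(O)ccc3[C@H]2c2c(O)cc3c(c2O)C(=O)C[C@@H](c2ccc(O)cc2)O3)c(OC)c1O | target

Total step count: 16. Longest linear sequence: 14 steps (steps 1 to 5 and 8 to 16, from 1). The aldehyde branch (steps 6 and 7) joins at step 8.

Steps least certain to work

Step 11 (key step). The most likely failure is that ring closure is slowed by the two ortho benzyloxy groups around the cationic carbon. Cation 17 could then lose the C3 proton. Re-protonation of the resulting stilbene would regenerate 17 without facial bias, so the C3 configuration would be lost. Cleavage of the acetal by adventitious acid is a lesser risk. The fallback sets out from diol 14 and returns at 18. It forms the C4–aryl bond intermolecularly and closes ring C afterwards at O1–C2. 14 is ionised with catalytic Sc(OTf)3 in the presence of a large excess of resorcinol F1. This small and symmetric nucleophile captures the cation through the carbon ortho to one hydroxyl and para to the other (the two such carbons are equivalent), and the same allylic-strain model predicts attack anti to ring B, giving 4-{(1S,2R)-2-[3-(benzyloxy)-2,4-dimethoxyphenyl]-1-[2,6-bis(benzyloxy)-4-(methoxymethoxy)phenyl]-3-hydroxypropyl}benzene-1,3-diol F2. A dilute Mitsunobu reaction (PPh3, DIAD, THF) between the primary alcohol and the ortho phenol gives the 7-hydroxychroman F3. Benzylation of the remaining phenol (BnBr, K2CO3, DMF) gives 18.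

Step 8. Aldehyde 11 is deactivated by three oxygen donors and shielded by two ortho substituents, and enolate 12 is aryl-stabilised. The addition may therefore be slow and the adduct may revert by retro-aldol reaction during work-up. The fallback sets out from acid 5 and returns at 18. It uses an aldol addition that is made irreversible by silylation. 5 is attached as in step 5 to the enantiomeric auxiliary (4R)-4-benzyl-1,3-oxazolidin-2-one F4 to give imide F5. A magnesium-catalysed anti aldol reaction with 11 (MgCl2 cat., Et3N, Me3SiCl, EtOAc, rt) gives the O-silylated anti adduct F6. The R auxiliary is chosen because the chelated magnesium enolate is attacked on the face opposite to that used by the boron enolate, so the α-carbon has the same configuration as in 13. The anti carbinol does not matter because it is erased later. LiBH4 then gives the primary alcohol F7, and a Mitsunobu reaction with 15 gives aryl ether F8. Sc(OTf)3 ionises the benzylic silyl ether of F8 to the same cation 17 and closes it to 18.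

Step 12. Lithiation may stray to C8 of ring A, which also lies between two ether oxygens, or to a benzylic OCH2 group followed by Wittig rearrangement. The fallback sets out from 18 and returns at aryllithium 19. It takes the regiochemistry from a phenol-directed halogenation. The acetal is removed under buffered conditions (Me3SiOTf, 2,2'-bipyridyl, CH2Cl2, 0 °C; then water) to give phenol F10. NBS (1.0 equiv, CH2Cl2, −78 °C) brominates ortho to the free hydroxyl on what is now the most activated ring, giving bromophenol F11. MOMCl and i-Pr2NEt restore the acetal in bromide F12. Bromine–lithium exchange with n-BuLi at −78 °C is faster than any deprotonation and gives 19, which is acetylated as in step 12 to 20.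

Step 15. The most likely failure is poor facial selectivity. The uncatalysed, base-promoted closure gives both C2 epimers, and the reversible oxa-Michael addition can level them over time. The fallback sets out from 20 and returns at 25. It makes the C2–aryl bond by asymmetric conjugate addition instead of the O1–C2 bond. Acid hydrolysis of the acetal (aq. HCl, THF) gives hydroxy ketone F13. Condensation with N,N-dimethylformamide dimethyl acetal gives enaminone F14, which cyclises on acid treatment with loss of dimethylamine to chromone F15. Addition of [4-(benzyloxy)phenyl]boronic acid F16, catalysed by monovalent rhodium ([RhCl(C2H4)2]2, an atropisomeric bisphosphine ligand, aq. KOH, dioxane), gives 25. The ligand enantiomer that leads to 2S is to be assigned on a simple chromone.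

Step 10. Activation of the β-branched primary alcohol may lead to elimination toward the 2-arylallyl system or to slow substitution, and the secondary carbinol may be drawn in. The fallback sets out from 14 and returns at 16. It separates activation from substitution. Selective sulfonylation of the primary hydroxyl (TsCl, Et3N, Me3N·HCl cat., CH2Cl2, 0 °C) gives tosylate F9, and displacement by the phenoxide of 15 (Cs2CO3, DMF, 50 °C) gives 16.

Further compounds

F1 | step 11 | resorcinol (benzene-1,3-diol) | Oc1cccc(O)c1
F2 | step 11 | 4-{(1S,2R)-2-[3-(benzyloxy)-2,4-dimethoxyphenyl]-1-[2,6-bis(benzyloxy)-4-(methoxymethoxy)phenyl]-3-hydroxypropyl}benzene-1,3-diol | COc1ccc([C@H](CO)[C@@H](c2ccc(O)cc2O)c2c(OCc3ccccc3)cc(OCOC)cc2OCc2ccccc2)c(OC)c1OCc1ccccc1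
F3 | step 11 | (3R,4S)-3-[3-(benzyloxy)-2,4-dimethoxyphenyl]-4-[2,6-bis(benzyloxy)-4-(methoxymethoxy)phenyl]chroman-7-ol | COc1ccc([C@@H]2COc3cc(O)ccc3[C@H]2c2c(OCc3ccccc3)cc(OCOC)cc2OCc2ccccc2)c(OC)c1OCc1ccccc1
F4 | step 8 | (4R)-4-benzyl-1,3-oxazolidin-2-one | O=C1N[C@H](Cc2ccccc2)CO1
F5 | step 8 | (4R)-4-benzyl-3-{2-[3-(benzyloxy)-2,4-dimethoxyphenyl]acetyl}-1,3-oxazolidin-2-one | COc1ccc(CC(=O)N2C(=O)OC[C@H]2Cc2ccccc2)c(OC)c1OCc1ccccc1
F6 | step 8 | (4R)-4-benzyl-3-{(2S,3R)-2-[3-(benzyloxy)-2,4-dimethoxyphenyl]-3-[2,6-bis(benzyloxy)-4-(methoxymethoxy)phenyl]-3-(trimethylsilyloxy)propanoyl}-1,3-oxazolidin-2-one | COc1ccc([C@H](C(=O)N2C(=O)OC[C@H]2Cc2ccccc2)[C@@H](O[Si](C)(C)C)c2c(OCc3ccccc3)cc(OCOC)cc2OCc2ccccc2)c(OC)c1OCc1ccccc1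
F7 | step 8 | (2R,3R)-2-[3-(benzyloxy)-2,4-dimethoxyphenyl]-3-[2,6-bis(benzyloxy)-4-(methoxymethoxy)phenyl]-3-(trimethylsilyloxy)propan-1-ol | COc1ccc([C@H](CO)[C@@H](O[Si](C)(C)C)c2c(OCc3ccccc3)cc(OCOC)cc2OCc2ccccc2)c(OC)c1OCc1ccccc1
F8 | step 8 | {(1R,2R)-2-[3-(benzyloxy)-2,4-dimethoxyphenyl]-1-[2,6-bis(benzyloxy)-4-(methoxymethoxy)phenyl]-3-[3-(benzyloxy)phenoxy]propoxy}trimethylsilane | COc1ccc([C@H](COc2cccc(OCc3ccccc3)c2)[C@@H](O[Si](C)(C)C)c2c(OCc3ccccc3)cc(OCOC)cc2OCc2ccccc2)c(OC)c1OCc1ccccc1
F9 | step 10 | (2R,3S)-2-[3-(benzyloxy)-2,4-dimethoxyphenyl]-3-[2,6-bis(benzyloxy)-4-(methoxymethoxy)phenyl]-3-hydroxypropyl 4-methylbenzenesulfonate | COc1ccc([C@H](COS(=O)(=O)c2ccc(C)cc2)[C@H](O)c2c(OCc3ccccc3)cc(OCOC)cc2OCc2ccccc2)c(OC)c1OCc1ccccc1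
F10 | step 12 | 3,5-bis(benzyloxy)-4-{(3R,4S)-7-(benzyloxy)-3-[3-(benzyloxy)-2,4-dimethoxyphenyl]chroman-4-yl}phenol | COc1ccc([C@@H]2COc3cc(OCc4ccccc4)ccc3[C@H]2c2c(OCc3ccccc3)cc(O)cc2OCc2ccccc2)c(OC)c1OCc1ccccc1
F11 | step 12 | 3,5-bis(benzyloxy)-4-{(3R,4S)-7-(benzyloxy)-3-[3-(benzyloxy)-2,4-dimethoxyphenyl]chroman-4-yl}-2-bromophenol | COc1ccc([C@@H]2COc3cc(OCc4ccccc4)ccc3[C@H]2c2c(OCc3ccccc3)cc(O)c(Br)c2OCc2ccccc2)c(OC)c1OCc1ccccc1
F12 | step 12 | (3R,4S)-7-(benzyloxy)-3-[3-(benzyloxy)-2,4-dimethoxyphenyl]-4-[2,6-bis(benzyloxy)-3-bromo-4-(methoxymethoxy)phenyl]chromane | COc1ccc([C@@H]2COc3cc(OCc4ccccc4)ccc3[C@H]2c2c(OCc3ccccc3)cc(OCOC)c(Br)c2OCc2ccccc2)c(OC)c1OCc1ccccc1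
F13 | step 15 | 1-{2,4-bis(benzyloxy)-3-[(3R,4S)-7-(benzyloxy)-3-(3-(benzyloxy)-2,4-dimethoxyphenyl)chroman-4-yl]-6-hydroxyphenyl}ethan-1-one | COc1ccc([C@@H]2COc3cc(OCc4ccccc4)ccc3[C@H]2c2c(OCc3ccccc3)cc(O)c(C(C)=O)c2OCc2ccccc2)c(OC)c1OCc1ccccc1
F14 | step 15 | (E)-1-{2,4-bis(benzyloxy)-3-[(3R,4S)-7-(benzyloxy)-3-(3-(benzyloxy)-2,4-dimethoxyphenyl)chroman-4-yl]-6-hydroxyphenyl}-3-(dimethylamino)prop-2-en-1-one | COc1ccc([C@@H]2COc3cc(OCc4ccccc4)ccc3[C@H]2c2c(OCc3ccccc3)cc(O)c(C(=O)/C=C/N(C)C)c2OCc2ccccc2)c(OC)c1OCc1ccccc1
F15 | step 15 | 5,7-bis(benzyloxy)-6-{(3R,4S)-7-(benzyloxy)-3-[3-(benzyloxy)-2,4-dimethoxyphenyl]chroman-4-yl}-4H-chromen-4-one | COc1ccc([C@@H]2COc3cc(OCc4ccccc4)ccc3[C@H]2c2c(OCc3ccccc3)cc3occc(=O)c3c2OCc2ccccc2)c(OC)c1OCc1ccccc1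
F16 | step 15 | [4-(benzyloxy)phenyl]boronic acid | OB(O)c1ccc(OCc2ccccc2)cc1
A1 | alternative 1 | protected target carrying four benzyl ethers and one benzyl carbonate | COc1ccc([C@@H]2COc3cc(OCc4ccccc4)ccc3[C@H]2c2c(OCc3ccccc3)cc3c(c2OCc2ccccc2)C(=O)C[C@@H](c2ccc(OC(=O)OCc4ccccc4)cc2)O3)c(OC)c1OCc1ccccc1
A2 | alternative 1 | (3S)-3-(3,5-bis(benzyloxy)-4-{(3R,4S)-7-(benzyloxy)-3-[3-(benzyloxy)-2,4-dimethoxyphenyl]chroman-4-yl}phenoxy)-3-{4-[(benzyloxycarbonyl)oxy]phenyl}propanoic acid | COc1ccc([C@@H]2COc3cc(OCc4ccccc4)ccc3[C@H]2c2c(OCc3ccccc3)cc(O[C@@H](CC(=O)O)c3ccc(OC(=O)OCc4ccccc4)cc3)cc2OCc2ccccc2)c(OC)c1OCc1ccccc1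
A3 | alternative 2 | 2-{(3R,4S)-7-(benzyloxy)-3-[3-(benzyloxy)-2,4-dimethoxyphenyl]chroman-4-yl}benzene-1,3,5-triol | COc1ccc([C@@H]2COc3cc(OCc4ccccc4)ccc3[C@H]2c2c(O)cc(O)cc2O)c(OC)c1OCc1ccccc1
A4 | alternative 2 | 3-{trans-7-(benzyloxy)-3-[3-(benzyloxy)-2,4-dimethoxyphenyl]chroman-4-yl}pentane-2,4-dione (configuration as in the SMILES) | COc1ccc([C@@H]2COc3cc(OCc4ccccc4)ccc3[C@H]2C(C(C)=O)C(C)=O)c(OC)c1OCc1ccccc1
A5 | alternative 3 | trans-7-(benzyloxy)-3-[3-(benzyloxy)-2,4-dimethoxyphenyl]-4-[2,6-bis(benzyloxy)-4-(methoxymethoxy)phenyl]chroman-2-ol (both anomers) | COc1ccc([C@@H]2C(O)Oc3cc(OCc4ccccc4)ccc3[C@H]2c2c(OCc3ccccc3)cc(OCOC)cc2OCc2ccccc2)c(OC)c1OCc1ccccc1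
A6 | alternative 3 | 2-[3-(benzyloxy)-2,4-dimethoxyphenyl]acetaldehyde | COc1ccc(CC=O)c(OC)c1OCc1ccccc1
A7 | alternative 3 | [4-(benzyloxy)-2-hydroxyphenyl][2,6-bis(benzyloxy)-4-(methoxymethoxy)phenyl]methanol (racemic) | OC(c1ccc(OCc2ccccc2)cc1O)c1c(OCc2ccccc2)cc(OCOC)cc1OCc1ccccc1
A8 | alternative 3 | 3-(benzyloxy)-6-{[2,6-bis(benzyloxy)-4-(methoxymethoxy)phenyl]methylidene}cyclohexa-2,4-dien-1-one | O=C1C=C(OCc2ccccc2)C=CC1=Cc1c(OCc2ccccc2)cc(OCOC)cc1OCc1ccccc1
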